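**Plan**

- Retrosynthesis: the 6-O-benzyl group is removed last, ring B is traced back to a 2-substituted cyclohexane-1,3-dione, and C1'–C2' and C1'–C6' are then cut to leave a 2-methylchromone and a five-carbon diester.
- Enabling feature: in ring B, C1' lies between the two oxygen-bearing carbons C2' and C6', which is the pattern of C2 of a cyclohexane-1,3-dione. C1' is also the acidic 2-methyl carbon of the chromone, vinylogous to C4=O.
- The chromone is cut at O1–C2 and C2–C3 (Claisen condensation, cyclodehydration) and at C4–C4a (directed lithiation/acylation). The ring A oxygens come from syringaldehyde by bromination/methoxylation and Baeyer–Villiger oxidation.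
- Forward order: fully substituted ring A, then pyranone ring C, then ring B by [5+1] annulation and iodine/methanol aromatisation (which gives the mono-methyl ether directly), then hydrogenolysis.
- Stereochemistry: the target has no stereocentre, so nothing has to be set; the symmetry of the dione makes the choice between its two carbonyls irrelevant.

Key step: step 8

Assumption: rotation about the C2–C1' bond is taken as fast, so the target is achiral and the request for a single enantiomer is met by the constitution alone.

**Route**

Step 1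
Reactants: 1 syringaldehyde (4-hydroxy-3,5-dimethoxybenzaldehyde)
Product: 2 4-(benzyloxy)-3,5-dimethoxybenzaldehyde
Conditions: BnBr, K2CO3, DMF, 60 °C
Reagents that add atoms: benzyl bromide, BrCc1ccccc1
Why: Williamson etherification of the phenoxide (acidified by the para-formyl group) should be clean, and the benzyl ether is chosen because it tolerates the base, organolithium, acid and iodine steps ahead and leaves by hydrogenolysis at the end.

Step 2
Reactants: 2 4-(benzyloxy)-3,5-dimethoxybenzaldehyde
Product: 3 4-(benzyloxy)-2-bromo-3,5-dimethoxybenzaldehyde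
Conditions: NBS (1.05 equiv), DMF, rt, dark
Reagents that add atoms: N-bromosuccinimide, O=C1CCC(=O)N1Br
Why: Electrophilic aromatic bromination should occur at C2 (equivalent to C6), which is ortho to one methoxy group and para to the other, while the unactivated benzyl ring stays untouched, as in the bromination of 3,4,5-trimethoxybenzaldehyde.

Step 3
Reactants: 3 4-(benzyloxy)-2-bromo-3,5-dimethoxybenzaldehyde
Product: 4 4-(benzyloxy)-2,3,5-trimethoxybenzaldehyde
Conditions: NaOMe, CuBr (10 mol%), DMF–MeOH, 100 °C
Reagents that add atoms: sodium methoxide, C[O-].[Na+]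
Why: Copper(I)-catalysed Ullmann-type methoxylation should replace the bromide, helped by the ortho-formyl group, in the same way that 5-bromovanillin is converted into syringaldehyde.

Step 4
Reactants: 4 4-(benzyloxy)-2,3,5-trimethoxybenzaldehyde
Product: 6 4-(benzyloxy)-2,3,5-trimethoxyphenol, via aryl formate 5 (not isolated)
Conditions: mCPBA, CH2Cl2, 0 °C → rt; aq. NaHCO3 wash; then K2CO3 (cat.), MeOH, rt
Reagents that add atoms: 3-chloroperoxybenzoic acid (mCPBA), OOC(=O)c1cccc(Cl)c1
Why: Baeyer–Villiger (Dakin-type) oxidation of an electron-rich benzaldehyde proceeds with aryl migration to the aryl formate, and mild transesterification with methanol then frees the phenol without touching the ethers.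

Step 5
Reactants: 6 4-(benzyloxy)-2,3,5-trimethoxyphenol
Product: 7 2-(benzyloxy)-1,3,4-trimethoxy-5-(methoxymethoxy)benzene
Conditions: NaH, MOMCl, DMF, 0 °C → rt
Reagents that add atoms: chloromethyl methyl ether, COCCl
Why: O-Alkylation of the sodium phenoxide with MOMCl installs an acetal that directs the following lithiation and is lost in the acid step that closes the pyranone.

Step 6
Reactants: 7 2-(benzyloxy)-1,3,4-trimethoxy-5-(methoxymethoxy)benzene; 8 N-methoxy-N-methylacetamide
Product: 10 1-[3-(benzyloxy)-2,4,5-trimethoxy-6-(methoxymethoxy)phenyl]ethan-1-one, via aryllithium 9 (not isolated)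
Conditions: n-BuLi (1.2 equiv), TMEDA, THF, −20 → 0 °C; then 8, −78 → 0 °C; H2O
Reagents that add atoms: none
Why: Directed ortho-metalation should take place at the only C–H of the central ring, which lies between the OMOM and OMe groups that cooperate in directing n-BuLi, and the aryllithium should add once to the Weinreb amide through a stable chelated tetrahedral adduct that releases the methyl ketone on work-up (Weinreb ketone synthesis).

Step 7
Reactants: 10 1-[3-(benzyloxy)-2,4,5-trimethoxy-6-(methoxymethoxy)phenyl]ethan-1-one; 11 ethyl acetate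
Product: 13 6-(benzyloxy)-5,7,8-trimethoxy-2-methyl-4H-chromen-4-one, via MOM-protected diketone 12 (not isolated)
Conditions: NaH, 11 (excess), THF, reflux; then conc. HCl, MeOH, 55 °C
Reagents that add atoms: none
Why: Crossed Claisen condensation of the methyl ketone enolate with ethyl acetate is driven by formation of the β-diketonate, and methanolic HCl then cleaves the MOM acetal so that the freed phenol adds to the distal carbonyl and water is lost (the classical cyclodehydration of o-hydroxyaryl β-diketones to 2-methylchromones).

Step 8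
Reactants: 13 6-(benzyloxy)-5,7,8-trimethoxy-2-methyl-4H-chromen-4-one; 14 dimethyl glutarate
Product: 16 2-[6-(benzyloxy)-5,7,8-trimethoxy-4-oxo-4H-chromen-2-yl]cyclohexane-1,3-dione (drawn as the diketone, expected to exist as its enol), via keto ester 15 (not isolated)
Conditions: LiHMDS (3.3 equiv), THF, −78 °C; 14 (1.3 equiv) added slowly; −78 → 60 °C; then 1 M HCl
Reagents that add atoms: none
Why: Proposed new method: LiHMDS removes a proton from the 2-methyl group (vinylogous to C4=O) and the dienolate attacks one ester of 14 through its exocyclic carbon to give keto ester 15, which is deprotonated at once at the now doubly activated CH2; on warming this stabilised carbanion attacks the second ester and expels methoxide, so that C1'–C6' follows C1'–C2' and ring B is closed. The closest known reactions are the γ-acylation of 2-methylchromone and 2-methyl-4-pyranone dienolates with esters such as diethyl oxalate and the double Claisen condensation of methyl ketones with glutarate diesters to 2-acylcyclohexane-1,3-diones; the step merges the two on a vinylogous methyl ketone. The ring closure is a 6-exo-trig Dieckmann-type acylation and should be pulled forward because the product is trapped as the highly delocalised enolate of a vinylogous triketone. No stereocentre is formed. The step needs deprotonation at the methyl group in preference to 1,4-addition at C2, which a hindered silylamide at −78 °C and the absence of any other acidic C–H in 13 (ring A is fully substituted) should secure; it also needs ring closure in preference to a second intermolecular acylation or capture of 15 by another dienolate, which slow addition of a small excess of 14, excess base and the entropic advantage of six-ring formation should secure.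

Step 9
Reactants: 16 2-[6-(benzyloxy)-5,7,8-trimethoxy-4-oxo-4H-chromen-2-yl]cyclohexane-1,3-dione
Product: 18 6-(benzyloxy)-2-(2-hydroxy-6-methoxyphenyl)-5,7,8-trimethoxy-4H-chromen-4-one, via vinylogous methyl ester 17 (not isolated)
Conditions: I2 (2.2 equiv), MeOH, reflux
Reagents that add atoms: methanol, CO
Why: Iodine in methanol is a known oxidative aromatisation of cyclohexane-1,3-diones, including 2-acyl ones, to 3-methoxyphenols: the HI formed catalyses enol etherification of one of the two equivalent carbonyls to vinylogous ester 17, α-iodination and loss of HI then aromatise the ring, and the second oxygen emerges as a phenol that methanol cannot etherify, so the mono-ether arises without a statistical methylation.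

Step 10
Reactants: 18 6-(benzyloxy)-2-(2-hydroxy-6-methoxyphenyl)-5,7,8-trimethoxy-4H-chromen-4-one
Product: 19 6,2'-dihydroxy-5,7,8,6'-tetramethoxyflavone
Conditions: H2 (1 atm), 10% Pd/C, EtOAc–MeOH, rt
Reagents that add atoms: none
Why: Hydrogenolysis of the aryl benzyl ether over Pd/C at one atmosphere should free the 6-OH while the chromone C2=C3 bond, the methyl ethers and the phenol are left alone, provided the reaction is stopped at full conversion.

**Compound list**

1 | syringaldehyde (4-hydroxy-3,5-dimethoxybenzaldehyde) | COc1cc(C=O)cc(OC)c1O | starting material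
2 | 4-(benzyloxy)-3,5-dimethoxybenzaldehyde | COc1cc(C=O)cc(OC)c1OCc1ccccc1 | intermediate
3 | 4-(benzyloxy)-2-bromo-3,5-dimethoxybenzaldehyde | COc1cc(C=O)c(Br)c(OC)c1OCc1ccccc1 | intermediate
4 | 4-(benzyloxy)-2,3,5-trimethoxybenzaldehyde | COc1cc(C=O)c(OC)c(OC)c1OCc1ccccc1 | intermediate
5 | 4-(benzyloxy)-2,3,5-trimethoxyphenyl formate | COc1cc(OC=O)c(OC)c(OC)c1OCc1ccccc1 | intermediate
6 | 4-(benzyloxy)-2,3,5-trimethoxyphenol | COc1cc(O)c(OC)c(OC)c1OCc1ccccc1 | intermediate
7 | 2-(benzyloxy)-1,3,4-trimethoxy-5-(methoxymethoxy)benzene | COCOc1cc(OC)c(OCc2ccccc2)c(OC)c1OC | intermediate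
8 | N-methoxy-N-methylacetamide | CON(C)C(C)=O | starting material
9 | [3-(benzyloxy)-2,4,5-trimethoxy-6-(methoxymethoxy)phenyl]lithium | [Li]c1c(OC)c(OCc2ccccc2)c(OC)c(OC)c1OCOC | intermediate
10 | 1-[3-(benzyloxy)-2,4,5-trimethoxy-6-(methoxymethoxy)phenyl]ethan-1-one | CC(=O)c1c(OC)c(OCc2ccccc2)c(OC)c(OC)c1OCOC | intermediate
11 | ethyl acetate | CCOC(C)=O | starting material
12 | 1-[3-(benzyloxy)-2,4,5-trimethoxy-6-(methoxymethoxy)phenyl]butane-1,3-dione | CC(=O)CC(=O)c1c(OC)c(OCc2ccccc2)c(OC)c(OC)c1OCOC | intermediate
13 | 6-(benzyloxy)-5,7,8-trimethoxy-2-methyl-4H-chromen-4-one | Cc1cc(=O)c2c(OC)c(OCc3ccccc3)c(OC)c(OC)c2o1 | intermediate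
14 | dimethyl glutarate (dimethyl pentanedioate) | COC(=O)CCCC(=O)OC | starting material
15 | methyl 6-[6-(benzyloxy)-5,7,8-trimethoxy-4-oxo-4H-chromen-2-yl]-5-oxohexanoate | COC(=O)CCCC(=O)Cc1cc(=O)c2c(OC)c(OCc3ccccc3)c(OC)c(OC)c2o1 | intermediate
16 | 2-[6-(benzyloxy)-5,7,8-trimethoxy-4-oxo-4H-chromen-2-yl]cyclohexane-1,3-dione | O=C1CCCC(=O)C1c1cc(=O)c2c(OC)c(OCc3ccccc3)c(OC)c(OC)c2o1 | intermediate
17 | 6-(benzyloxy)-5,7,8-trimethoxy-2-(2-methoxy-6-oxocyclohex-1-en-1-yl)-4H-chromen-4-one | COC1=C(c2cc(=O)c3c(OC)c(OCc4ccccc4)c(OC)c(OC)c3o2)C(=O)CCC1 | intermediate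
18 | 6-(benzyloxy)-2-(2-hydroxy-6-methoxyphenyl)-5,7,8-trimethoxy-4H-chromen-4-one | COc1cccc(O)c1-c1cc(=O)c2c(OC)c(OCc3ccccc3)c(OC)c(OC)c2o1 | intermediate
19 | 6,2'-dihydroxy-5,7,8,6'-tetramethoxyflavone (6-hydroxy-2-(2-hydroxy-6-methoxyphenyl)-5,7,8-trimethoxy-4H-chromen-4-one) | COc1cccc(O)c1-c1cc(=O)c2c(OC)c(O)c(OC)c(OC)c2o1 | target

**Count and risks**

Total step count: 10. Longest linear sequence: 10 steps (1 to 19).

Steps most likely to fail:

1. Step 8, the step marked as new. The sequence may stall after the first acylation. The dienolate may also be diverted by conjugate addition to a second chromone molecule, by proton transfer from the diester, or by one glutarate bridging two chromones. The fallback brings ring B in preformed by the classical chalcone route and sets out from ketone 10. Claisen–Schmidt condensation (KOH, EtOH, rt) of 10 with 2-(benzyloxy)-6-methoxybenzaldehyde F1 (from commercial 2-hydroxy-6-methoxybenzaldehyde, BnBr, K2CO3) should give the MOM-protected chalcone (2E)-1-[3-(benzyloxy)-2,4,5-trimethoxy-6-(methoxymethoxy)phenyl]-3-[2-(benzyloxy)-6-methoxyphenyl]prop-2-en-1-one F2. Methanolic HCl should remove the MOM group to give the 2'-hydroxychalcone (2E)-1-[3-(benzyloxy)-6-hydroxy-2,4,5-trimethoxyphenyl]-3-[2-(benzyloxy)-6-methoxyphenyl]prop-2-en-1-one F3. Iodine (cat.) in DMSO at 120 °C should then close and dehydrogenate it to 6-(benzyloxy)-2-[2-(benzyloxy)-6-methoxyphenyl]-5,7,8-trimethoxy-4H-chromen-4-one F4. Hydrogenolysis of both benzyl ethers (H2, Pd/C) comes back to the route at target 19.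

2. Step 9. The vinylogous ester may be ketalised further before dehydrogenation, so that both ring B oxygens end up methylated. The dehydrogenation may also stop short, or the new phenol ring may be iodinated. The fallback sets out from dione 16 and separates etherification from dehydrogenation. Acid-catalysed enol etherification (MeOH, HC(OMe)3, TsOH cat.) should give 17, which is isolated. Kinetic α'-deprotonation and selenenylation (LiHMDS, PhSeCl, THF, −78 °C) should then give racemic 6-(benzyloxy)-5,7,8-trimethoxy-2-[2-methoxy-6-oxo-5-(phenylselanyl)cyclohex-1-en-1-yl]-4H-chromen-4-one F5. Oxidation with H2O2 (CH2Cl2, pyridine, 0 °C → rt) should trigger selenoxide syn-elimination and tautomerisation, which comes back to the route at 18.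

3. Step 6. Lithiation at the benzylic CH2 followed by [1,2]-Wittig rearrangement may compete with ring metalation. Proton transfer from the amide to the aryllithium may also return protonated arene 7. The fallback avoids organolithium chemistry and sets out from phenol 6. Friedel–Crafts/Fries acetylation (Ac2O, BF3·OEt2, 0 °C → rt) should be possible at low temperature because the free position is ortho, ortho and para to three oxygens, and should give 1-[3-(benzyloxy)-6-hydroxy-2,4,5-trimethoxyphenyl]ethan-1-one F6. Claisen condensation with ethyl acetate 11 (NaH, THF, reflux) should give 1-[3-(benzyloxy)-6-hydroxy-2,4,5-trimethoxyphenyl]butane-1,3-dione F7. Cyclodehydration (AcOH, cat. H2SO4, 60 °C) comes back to the route at 13.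

**Further compounds**

F1 | step 8 | 2-(benzyloxy)-6-methoxybenzaldehyde | COc1cccc(OCc2ccccc2)c1C=O
F2 | step 8 | (2E)-1-[3-(benzyloxy)-2,4,5-trimethoxy-6-(methoxymethoxy)phenyl]-3-[2-(benzyloxy)-6-methoxyphenyl]prop-2-en-1-one | COCOc1c(OC)c(OC)c(OCc2ccccc2)c(OC)c1C(=O)/C=C/c1c(OC)cccc1OCc1ccccc1
F3 | step 8 | (2E)-1-[3-(benzyloxy)-6-hydroxy-2,4,5-trimethoxyphenyl]-3-[2-(benzyloxy)-6-methoxyphenyl]prop-2-en-1-one | Oc1c(OC)c(OC)c(OCc2ccccc2)c(OC)c1C(=O)/C=C/c1c(OC)cccc1OCc1ccccc1
F4 | step 8 | 6-(benzyloxy)-2-[2-(benzyloxy)-6-methoxyphenyl]-5,7,8-trimethoxy-4H-chromen-4-one | COc1cccc(OCc2ccccc2)c1-c1cc(=O)c2c(OC)c(OCc3ccccc3)c(OC)c(OC)c2o1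
F5 | step 9 | 6-(benzyloxy)-5,7,8-trimethoxy-2-[2-methoxy-6-oxo-5-(phenylselanyl)cyclohex-1-en-1-yl]-4H-chromen-4-one (racemic) | COC1=C(c2cc(=O)c3c(OC)c(OCc4ccccc4)c(OC)c(OC)c3o2)C(=O)C([Se]c2ccccc2)CC1
F6 | step 6 | 1-[3-(benzyloxy)-6-hydroxy-2,4,5-trimethoxyphenyl]ethan-1-one | CC(=O)c1c(O)c(OC)c(OC)c(OCc2ccccc2)c1OC
F7 | step 6 | 1-[3-(benzyloxy)-6-hydroxy-2,4,5-trimethoxyphenyl]butane-1,3-dione | CC(=O)CC(=O)c1c(O)c(OC)c(OC)c(OCc2ccccc2)c1OC
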